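Assumption: the SMILES encodes the (3S) isoflavan (C2 > quinone carbon > C4 > H), and that is the enantiomer made.

**Retrosynthetic overview**
1. The quinone is unmasked last: global hydrogenolysis of three benzyl ethers, then aerobic oxidation of the ring B hydroquinone only.
2. C3 is set by iridium-catalysed asymmetric hydrogenation of the isoflav-3-ene.
3. The isoflavene comes from a late Suzuki–Miyaura coupling of a 3-bromo-2H-chromene (fragment A: ring A plus the pyran ring) with a ring B aryl pinacol boronate (fragment B).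
4. Fragment A: resorcinol → syringol → benzyl ether → formylation/Dakin phenol → propargyl ether → Claisen cyclisation (pyran ring formed) → bromohydrin → vinyl bromide. Fragment B: catechol → 2,3-dimethoxyphenol → quinone → hydroquinone dibenzyl ether → bromide → boronate.
5. Ring order: both benzene rings are present from the start; the pyran ring is closed before the coupling; the quinone oxidation level appears in the final step.

**Fragment B (ring B)**

Step 1
Reactants: 1 catechol
Product: 2 1,2-dimethoxybenzene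
Conditions: MeI, K2CO3, acetone, reflux
Reagents that add atoms: iodomethane, CI
Why: Williamson O-methylation of both phenoxides by SN2 on MeI.

Step 2
Reactants: 2 1,2-dimethoxybenzene
Product: 5 2,3-dimethoxyphenol, via 2,3-dimethoxyphenyllithium 3 (not isolated), via dimethyl 2,3-dimethoxyphenylboronate 4 (not isolated)
Conditions: n-BuLi, TMEDA, Et2O, 0 °C to rt; B(OMe)3, −78 °C to rt; AcOH, 30% H2O2, 0 °C to rt
Reagents that add atoms: hydrogen peroxide, OO (phenol oxygen of 5); n-butyllithium, [Li]CCCC (lithium of 3); trimethyl borate, COB(OC)OC (boron and methoxy groups of 4)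
Why: Directed ortho-metalation next to OMe, borylation and oxidative C–B to C–O migration give the phenol at the only position flanking the dimethoxy unit.

Step 3
Reactants: 5 2,3-dimethoxyphenol
Product: 6 2,3-dimethoxy-1,4-benzoquinone
Conditions: K2[ON(SO3)2] (Fremy's salt, 2.2 equiv), KH2PO4, H2O/acetone, rt
Reagents that add atoms: potassium nitrosodisulfonate, [K+].[K+].[O]N(S(=O)(=O)[O-])S(=O)(=O)[O-]
Why: Teuber oxidation of a phenol with a free para position delivers the para-quinone.

Step 4
Reactants: 6 2,3-dimethoxy-1,4-benzoquinone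
Product: 7 2,3-dimethoxybenzene-1,4-diol
Conditions: Na2S2O4, H2O/EtOAc, rt, N2
Reagents that add atoms: none
Why: Dithionite reduction of the quinone to the hydroquinone is fast and clean.

Step 5
Reactants: 7 2,3-dimethoxybenzene-1,4-diol
Product: 8 1,4-bis(benzyloxy)-2,3-dimethoxybenzene
Conditions: BnBr, K2CO3, DMF, rt, N2
Reagents that add atoms: benzyl bromide, BrCc1ccccc1
Why: Williamson benzylation masks the hydroquinone as ethers that are later removed by hydrogenolysis.

Step 6
Reactants: 8 1,4-bis(benzyloxy)-2,3-dimethoxybenzene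
Product: 9 1,4-bis(benzyloxy)-5-bromo-2,3-dimethoxybenzene
Conditions: NBS (1.0 equiv), MeCN, 0 °C
Reagents that add atoms: N-bromosuccinimide, O=C1CCC(=O)N1Br
Why: Electrophilic aromatic bromination of the tetra-alkoxybenzene at one of its two equivalent free positions; the benzyl rings are far less reactive.

Step 7
Reactants: 9 1,4-bis(benzyloxy)-5-bromo-2,3-dimethoxybenzene
Product: 10 2-[2,5-bis(benzyloxy)-3,4-dimethoxyphenyl]-4,4,5,5-tetramethyl-1,3,2-dioxaborolane
Conditions: B2pin2, PdCl2(dppf) (3 mol %), KOAc, dioxane, 90 °C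
Reagents that add atoms: bis(pinacolato)diboron, CC1(C)OB(OC1(C)C)B1OC(C)(C)C(C)(C)O1
Why: Miyaura borylation converts the aryl bromide into a bench-stable pinacol boronate without organolithium chemistry next to benzyl ethers.

**Fragment A (ring A and pyran ring)**

Step 8
Reactants: 11 resorcinol
Product: 12 1,3-dimethoxybenzene
Conditions: MeI, K2CO3, acetone, reflux
Reagents that add atoms: iodomethane, CI
Why: Williamson O-methylation of both phenoxides.

Step 9
Reactants: 12 1,3-dimethoxybenzene
Product: 15 2,6-dimethoxyphenol, via 2,6-dimethoxyphenyllithium 13 (not isolated), via dimethyl 2,6-dimethoxyphenylboronate 14 (not isolated)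
Conditions: n-BuLi, THF, 0 °C to rt; B(OMe)3, −78 °C to rt; AcOH, 30% H2O2, 0 °C to rt
Reagents that add atoms: hydrogen peroxide, OO (phenol oxygen of 15); n-butyllithium, [Li]CCCC (lithium of 13); trimethyl borate, COB(OC)OC (boron and methoxy groups of 14)
Why: Directed ortho-metalation occurs at C2 between the two methoxy groups, and boronate oxidation installs the future 7-OH.

Step 10
Reactants: 15 2,6-dimethoxyphenol
Product: 16 2-(benzyloxy)-1,3-dimethoxybenzene
Conditions: BnBr, K2CO3, DMF, 60 °C
Reagents that add atoms: benzyl bromide, BrCc1ccccc1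
Why: Williamson benzylation protects the future 7-OH as the same hydrogenolysable ether used on ring B.

Step 11
Reactants: 16 2-(benzyloxy)-1,3-dimethoxybenzene
Product: 18 3-(benzyloxy)-2,4-dimethoxybenzaldehyde, via iminium chloride 17 (not isolated)
Conditions: POCl3, DMF, 0 to 75 °C; then H2O, rt
Reagents that add atoms: N,N-dimethylformamide, CN(C)C=O (formyl carbon of 18, CH=NMe2 of 17); water, O (carbonyl oxygen of 18); phosphoryl chloride, O=P(Cl)(Cl)Cl (chloride of 17)
Why: Vilsmeier–Haack formylation of a 1,2,3-trialkoxybenzene goes to C4 (para to one OMe, ortho to the other), as in the 2,3,4-trimethoxybenzaldehyde case.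

Step 12
Reactants: 18 3-(benzyloxy)-2,4-dimethoxybenzaldehyde
Product: 20 3-(benzyloxy)-2,4-dimethoxyphenol, via aryl formate 19 (not isolated)
Conditions: mCPBA, CH2Cl2, rt; then K2CO3 (cat.), MeOH, rt
Reagents that add atoms: 3-chloroperbenzoic acid, OOC(=O)c1cccc(Cl)c1
Why: Dakin-type Baeyer–Villiger oxidation with migration of the electron-rich aryl group, then formate methanolysis, turns CHO into the phenol that becomes O1.

Step 13
Reactants: 20 3-(benzyloxy)-2,4-dimethoxyphenol; 21 propargyl bromide
Product: 22 2-(benzyloxy)-1,3-dimethoxy-4-(prop-2-yn-1-yloxy)benzene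
Conditions: K2CO3, acetone, reflux
Reagents that add atoms: none
Why: Williamson O-propargylation brings in the three carbons C2, C3 and C4 of the pyran ring.

Step 14
Reactants: 22 2-(benzyloxy)-1,3-dimethoxy-4-(prop-2-yn-1-yloxy)benzene
Product: 23 7-(benzyloxy)-6,8-dimethoxy-2H-chromene
Conditions: PhNEt2, 200 °C
Reagents that add atoms: none
Why: Aromatic propargyl Claisen rearrangement to the only free ortho position, 1,5-hydrogen shift and 6π oxa-electrocyclisation close the pyran ring.

Step 15
Reactants: 23 7-(benzyloxy)-6,8-dimethoxy-2H-chromene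
Product: 24 rac-(3R,4R)-7-(benzyloxy)-3-bromo-6,8-dimethoxychroman-4-ol (trans)
Conditions: NBS, DMSO/H2O, 0 °C
Reagents that add atoms: N-bromosuccinimide, O=C1CCC(=O)N1Br; water, O
Why: Bromohydrin formation: the bromonium ion is opened by water anti at the benzylic C4, giving the racemic trans isomer, whose stereocentres are erased in the next step.

Step 16
Reactants: 24 rac-(3R,4R)-7-(benzyloxy)-3-bromo-6,8-dimethoxychroman-4-ol
Product: 25 7-(benzyloxy)-3-bromo-6,8-dimethoxy-2H-chromene
Conditions: TsOH·H2O (cat.), toluene, 80 °C, 4 Å MS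
Reagents that add atoms: none
Why: Acid-catalysed E1 dehydration through the oxygen-stabilised benzylic cation can only place the double bond at C3=C4, giving the vinyl bromide.

**Coupling and endgame**

Step 17
Reactants: 25 7-(benzyloxy)-3-bromo-6,8-dimethoxy-2H-chromene; 10 2-[2,5-bis(benzyloxy)-3,4-dimethoxyphenyl]-4,4,5,5-tetramethyl-1,3,2-dioxaborolane
Product: 26 7-(benzyloxy)-3-[2,5-bis(benzyloxy)-3,4-dimethoxyphenyl]-6,8-dimethoxy-2H-chromene
Conditions: Pd(OAc)2 (3 mol %), SPhos, K3PO4, toluene/H2O, 80 °C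
Reagents that add atoms: none
Why: Suzuki–Miyaura coupling of an alkenyl bromide with an aryl boronate; the bulky electron-rich biaryl phosphine handles the ortho-benzyloxy partner.

Step 18
Reactants: 26 7-(benzyloxy)-3-[2,5-bis(benzyloxy)-3,4-dimethoxyphenyl]-6,8-dimethoxy-2H-chromene
Product: 27 (3S)-7-(benzyloxy)-3-[2,5-bis(benzyloxy)-3,4-dimethoxyphenyl]-6,8-dimethoxychromane
Conditions: H2 (50 bar), [Ir(cod)((4R,5R)-ThrePHOX)][B(3,5-(CF3)2C6H3)4] (2 mol %), CH2Cl2, rt
Reagents that add atoms: none
Why: Iridium-catalysed asymmetric hydrogenation of the trisubstituted styrenyl alkene, in which the chiral P,N ligand shields one alkene face so that both hydrogens add to the face that makes C3 S; I have not established which ligand hand gives 3S for this substrate, so the first run is checked by chiral HPLC and CD and the mirror-image complex is used if it gives 3R; the homogeneous catalyst leaves the benzyl ethers intact.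

Step 19
Reactants: 27 (3S)-7-(benzyloxy)-3-[2,5-bis(benzyloxy)-3,4-dimethoxyphenyl]-6,8-dimethoxychromane
Product: 29 5-[(3S)-7-hydroxy-6,8-dimethoxy-3,4-dihydro-2H-chromen-3-yl]-2,3-dimethoxycyclohexa-2,5-diene-1,4-dione, via hydroquinone triol 28 (not isolated)
Conditions: H2 (1 atm), Pd/C, EtOAc/MeOH, rt; then purge and stir under air, rt
Reagents that add atoms: none
Why: Hydrogenolysis removes all three benzyl ethers, and Pd/C-mediated aerobic dehydrogenation then oxidises only the easily oxidised ring B hydroquinone to the quinone (water as by-product), leaving the ring A phenol and the non-acidic C3 centre untouched under neutral conditions.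

**Compound list**
1 | catechol | Oc1ccccc1O | starting material
2 | 1,2-dimethoxybenzene | COc1ccccc1OC | intermediate
3 | 2,3-dimethoxyphenyllithium | [Li]c1cccc(OC)c1OC | intermediate
4 | dimethyl (2,3-dimethoxyphenyl)boronate | COB(OC)c1cccc(OC)c1OC | intermediate
5 | 2,3-dimethoxyphenol | COc1cccc(O)c1OC | intermediate
6 | 2,3-dimethoxy-1,4-benzoquinone | COC1=C(OC)C(=O)C=CC1=O | intermediate
7 | 2,3-dimethoxybenzene-1,4-diol | COc1c(O)ccc(O)c1OC | intermediate
8 | 1,4-bis(benzyloxy)-2,3-dimethoxybenzene | COc1c(OCc2ccccc2)ccc(OCc3ccccc3)c1OC | intermediate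
9 | 1,4-bis(benzyloxy)-5-bromo-2,3-dimethoxybenzene | COc1c(OCc2ccccc2)cc(Br)c(OCc3ccccc3)c1OC | intermediate
10 | 2-[2,5-bis(benzyloxy)-3,4-dimethoxyphenyl]-4,4,5,5-tetramethyl-1,3,2-dioxaborolane | COc1c(OCc2ccccc2)cc(B3OC(C)(C)C(C)(C)O3)c(OCc4ccccc4)c1OC | intermediate
11 | resorcinol | Oc1cccc(O)c1 | starting material
12 | 1,3-dimethoxybenzene | COc1cccc(OC)c1 | intermediate
13 | 2,6-dimethoxyphenyllithium | [Li]c1c(OC)cccc1OC | intermediate
14 | dimethyl (2,6-dimethoxyphenyl)boronate | COB(OC)c1c(OC)cccc1OC | intermediate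
15 | 2,6-dimethoxyphenol | COc1cccc(OC)c1O | intermediate
16 | 2-(benzyloxy)-1,3-dimethoxybenzene | COc1cccc(OC)c1OCc1ccccc1 | intermediate
17 | N-[3-(benzyloxy)-2,4-dimethoxybenzylidene]-N-methylmethanaminium chloride | COc1ccc(C=[N+](C)C)c(OC)c1OCc1ccccc1.[Cl-] | intermediate
18 | 3-(benzyloxy)-2,4-dimethoxybenzaldehyde | COc1ccc(C=O)c(OC)c1OCc1ccccc1 | intermediate
19 | 3-(benzyloxy)-2,4-dimethoxyphenyl formate | COc1ccc(OC=O)c(OC)c1OCc1ccccc1 | intermediate
20 | 3-(benzyloxy)-2,4-dimethoxyphenol | COc1ccc(O)c(OC)c1OCc1ccccc1 | intermediate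
21 | propargyl bromide (3-bromoprop-1-yne) | C#CCBr | starting material
22 | 2-(benzyloxy)-1,3-dimethoxy-4-(prop-2-yn-1-yloxy)benzene | COc1ccc(OCC#C)c(OC)c1OCc1ccccc1 | intermediate
23 | 7-(benzyloxy)-6,8-dimethoxy-2H-chromene | COc1cc2C=CCOc2c(OC)c1OCc1ccccc1 | intermediate
24 | rac-(3R,4R)-7-(benzyloxy)-3-bromo-6,8-dimethoxychroman-4-ol (trans, racemic; one enantiomer drawn) | COc1cc2[C@@H](O)[C@H](Br)COc2c(OC)c1OCc1ccccc1 | intermediate
25 | 7-(benzyloxy)-3-bromo-6,8-dimethoxy-2H-chromene | COc1cc2C=C(Br)COc2c(OC)c1OCc1ccccc1 | intermediate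
26 | 7-(benzyloxy)-3-[2,5-bis(benzyloxy)-3,4-dimethoxyphenyl]-6,8-dimethoxy-2H-chromene | COc1cc2C=C(c3cc(OCc4ccccc4)c(OC)c(OC)c3OCc5ccccc5)COc2c(OC)c1OCc6ccccc6 | intermediate
27 | (3S)-7-(benzyloxy)-3-[2,5-bis(benzyloxy)-3,4-dimethoxyphenyl]-6,8-dimethoxychromane | COc1cc2C[C@@H](c3cc(OCc4ccccc4)c(OC)c(OC)c3OCc5ccccc5)COc2c(OC)c1OCc6ccccc6 | intermediate
28 | 2-[(3S)-7-hydroxy-6,8-dimethoxy-3,4-dihydro-2H-chromen-3-yl]-5,6-dimethoxybenzene-1,4-diol | COc1cc2C[C@@H](c3cc(O)c(OC)c(OC)c3O)COc2c(OC)c1O | intermediate
29 | 5-[(3S)-7-hydroxy-6,8-dimethoxy-3,4-dihydro-2H-chromen-3-yl]-2,3-dimethoxycyclohexa-2,5-diene-1,4-dione (CNP0121136.1) | COC1=C(OC)C(=O)C([C@H]2COc3c(cc(OC)c(O)c3OC)C2)=CC1=O | target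

**Totals**
Total step count: 19 (fragment B steps 1–7, fragment A steps 8–16, joint steps 17–19).
Longest linear sequence: 12 steps (steps 8–16, then 17–19), which is 12/19 of the total.

**Steps most likely to fail, with fallbacks**

Step 18 (asymmetric hydrogenation). The ortho-benzyloxy aryl group makes the trisubstituted alkene hindered, so conversion or enantioselectivity may be poor, and the sense of induction is not known in advance. The fallback replaces catalyst control by resolution. It sets out from 26, which is hydrogenated with the achiral complex [Ir(cod)(PCy3)(py)]PF6 under H2 in CH2Cl2 to the racemic tribenzyl isoflavan F1. Preparative chiral SFC on an amylose carbamate phase then gives 27, while the (3R)-enantiomer F2 is set aside. The route is rejoined at 27.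

Step 15 (bromohydrin formation). NBS may brominate C5 of the very electron-rich ring A, or the labile benzylic bromohydrin may oligomerise. The fallback avoids electrophilic halogen and changes the coupling handle. It sets out from 23, which is epoxidised with dimethyldioxirane in acetone at −20 °C to the racemic cis-3,4-epoxide F3. Catalytic ZnI2 induces Meinwald rearrangement (C4–O ionisation, 1,2-hydride shift) to 7-(benzyloxy)-6,8-dimethoxychroman-3-one F4. NaH and PhNTf2 in THF trap the arene-conjugated enolate as the enol triflate F5. Suzuki coupling of F5 with 10 under the step 17 conditions rejoins the route at 26, bypassing 24 and 25.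

Step 17 (Suzuki coupling). The electron-rich ortho-alkoxy boronate may protodeboronate in aqueous base before it transmetalates. The fallback uses a base-free Negishi coupling that bypasses 10. It sets out from 9, which undergoes bromine–lithium exchange with n-BuLi in THF at −78 °C to the aryllithium F6. ZnCl2 converts this into the arylzinc chloride F7, which is coupled with 25 using Pd(OAc)2/SPhos in THF at 50 °C. The route is rejoined at 26.

**Further compounds**
F1 | step 18 | racemic 7-(benzyloxy)-3-[2,5-bis(benzyloxy)-3,4-dimethoxyphenyl]-6,8-dimethoxychromane | COc1cc2CC(c3cc(OCc4ccccc4)c(OC)c(OC)c3OCc5ccccc5)COc2c(OC)c1OCc6ccccc6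
F2 | step 18 | (3R)-7-(benzyloxy)-3-[2,5-bis(benzyloxy)-3,4-dimethoxyphenyl]-6,8-dimethoxychromane | COc1cc2C[C@H](c3cc(OCc4ccccc4)c(OC)c(OC)c3OCc5ccccc5)COc2c(OC)c1OCc6ccccc6
F3 | step 15 | rac-cis-7-(benzyloxy)-3,4-epoxy-6,8-dimethoxychromane (one enantiomer drawn) | COc1cc2[C@H]3O[C@H]3COc2c(OC)c1OCc1ccccc1
F4 | step 15 | 7-(benzyloxy)-6,8-dimethoxychroman-3-one | COc1cc2CC(=O)COc2c(OC)c1OCc1ccccc1
F5 | step 15 | 7-(benzyloxy)-6,8-dimethoxy-2H-chromen-3-yl trifluoromethanesulfonate | COc1cc2C=C(OS(=O)(=O)C(F)(F)F)COc2c(OC)c1OCc1ccccc1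
F6 | step 17 | [2,5-bis(benzyloxy)-3,4-dimethoxyphenyl]lithium | [Li]c1cc(OCc2ccccc2)c(OC)c(OC)c1OCc1ccccc1
F7 | step 17 | [2,5-bis(benzyloxy)-3,4-dimethoxyphenyl]zinc chloride | Cl[Zn]c1cc(OCc2ccccc2)c(OC)c(OC)c1OCc1ccccc1
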